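Saturday's run holds less first nucleophile than Tuesday's and reads a higher ratio of other capture product to target, 6.57 against 5.62 at 10.0 d, so, as far as readings with this scatter show, the two nucleophiles seem to compete.

| flask | substrate | first nucleophile | second nucleophile | remark | time |
|---|---|---|---|---|---|
| Saturday's | 0.20 M | 0.17 M | 0.22 M | run made earlier |  |
| Tuesday's | 0.20 M | 0.39 M | 0.22 M | run made earlier |  |
| flask | 0.20 M | 0.260 M | 0.220 M |  | 10 d |

| run | time / d | other capture product / % | target / % |
|---|---|---|---|
| Saturday's | 2.08 | 37 | 6 |
| Saturday's | 4.00 | 41 | 7 |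
| Saturday's | 6.00 | 43 | 6 |
| Saturday's | 8.00 | 44 | 8 |
| Saturday's | 10.0 | 46 | 7 |
| Saturday's | 12.0 | 44 | 5 |
| Tuesday's | 0.833 | 20 | 7 |
| Tuesday's | 2.50 | 38 | 9 |
| Tuesday's | 4.00 | 42 | 11 |
| Tuesday's | 6.00 | 43 | 8 |
| Tuesday's | 10.0 | 45 | 8 |
| Tuesday's | 12.0 | 41 | 11 |

(readings scatter by 1.5 percentage points)



* ratio of other capture product to target at 1.0 h
* ratio of other capture product to target at 10 d

I suppose that they compete for one short-lived species, taken as used up as fast as it forms, so that the ratio made at any moment is the capture number ρ, the selectivity factor S times c(second nucleophile)/c(first nucleophile). Tuesday's earliest reading gives a ratio of 2.86 at 0.833 d, and from it S, what second nucleophile captures for each capture by first nucleophile at equal concentrations, reads 5.06. The flask's charges then give ρ = 4.29, which is my figure for 1.0 h. Tuesday's reading at 10.0 d is twice that early one, so in these readings ρ serves for the start of Tuesday's run and not for its end, and since the early reading may already sit on that climb, I hold ρ as a high figure. For 10 d I interpolate the two runs in c(first nucleophile) and get 6.18.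

The forecast gives 4.5 and 5.7, calling the early figure “poorly constrained, since no run sampled that early”; both differ from mine.

The flask gives 2.87 at 1.0 h and 6.56 at 10 d.

    second nucleophile + intermediate → other capture product (k = 1600 M⁻¹ h⁻¹)
    2 first nucleophile → homo dimer (k = 0.0830 M⁻¹ h⁻¹)
    substrate → intermediate (k = 0.0340 h⁻¹)
    second nucleophile + target → over-reaction product (k = 0.0140 M⁻¹ h⁻¹)
    first nucleophile + intermediate → target (k = 480 M⁻¹ h⁻¹)
    intermediate → solvolysis product (k = 280 h⁻¹)

The flask's early ratio is 0.670 of ρ. The neighbouring flask with 0.37 M of second nucleophile has ρ = 7.21 by the same S, and it gives 4.84 at 1.0 h, which is 0.671 of its ρ. At 10 d that neighbour's ratio is 16.8, with target at 3.49%.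

Readings and results are simulated for substances that don't exist; the scatter is artificial.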